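**Strategy**

The cyclohexenone ring (C4a, C5, C6, C7, C8, C8a) is cut at C5–C6 and C7–C8. C6 and C7, with both oxygens and the methyl group, then come from methylglyoxal; C5–C4a=C8a–C8 comes from a 1-silyloxydiene that already carries the C1 oxygen and the enyne for the pyran ring. In one flask an enantioselective vinylogous Mukaiyama aldol joins C5 to C6, and a chiral carbene catalyst then adds the freed C8 aldehyde to the C7 ketone (crossed benzoin). This uses the C8(=O)–C7(OH) acyloin and the vinylogous aldol relation of C6–OH to C8=O through C4a=C8a. The pyran ring is closed late by 6-endo hydroalkoxylation.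

Key step: step 6

Remark: 3 is taken as the purchasable trans isomer and 8 is used as freshly distilled, water-free monomer; ring atoms are named by isochromene numbering (C1, O2, C3, C4, C4a, C5 to C8, C8a) throughout.

**Route**

Step 1
Reactants: 1 diethyl 2-acetylpropanedioate
Product: 2 diethyl 2-[1-(trifluoromethylsulfonyloxy)ethylidene]propanedioate
Conditions: Tf2O, Et3N, CH2Cl2, −78 to 0 °C
Reagents that add atoms: trifluoromethanesulfonic anhydride O=S(=O)(OS(=O)(=O)C(F)(F)F)C(F)(F)F
Why: O-sulfonylation of the enolised 2-acylmalonate (enol triflate formation) should give the tetrasubstituted vinyl triflate, with no geometry to control because the two ester groups are identical.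

Step 2
Reactants: 2 diethyl 2-[1-(trifluoromethylsulfonyloxy)ethylidene]propanedioate; 3 (3E)-pent-3-en-1-yne
Product: 4 diethyl 2-[(5E)-hept-5-en-3-yn-2-ylidene]propanedioate
Conditions: Pd(PPh3)4 (5 mol %), CuI (10 mol %), iPr2NEt, THF, 23 °C
Reagents that add atoms: none
Why: Sonogashira coupling of the electron-poor vinyl triflate with the terminal alkyne should be fast, and the E-propenyl geometry is carried over from 3.

Step 3
Reactants: 4 diethyl 2-[(5E)-hept-5-en-3-yn-2-ylidene]propanedioate
Product: 5 2-[(5E)-hept-5-en-3-yn-2-ylidene]propane-1,3-diol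
Conditions: iBu2AlH (DIBAL-H, 4.5 equiv), CH2Cl2, −78 to 0 °C; Rochelle salt work-up
Reagents that add atoms: none
Why: 1,2-reduction of both conjugated esters by the aluminium hydride (ester to allylic alcohol reduction) should give the symmetric 2-alkylidene-1,3-diol without touching the enyne.

Step 4
Reactants: 5 2-[(5E)-hept-5-en-3-yn-2-ylidene]propane-1,3-diol
Product: 6 (6E)-2-(hydroxymethyl)-3-methylocta-2,6-dien-4-ynal (both C2=C3 isomers, used together)
Conditions: activated MnO2 (excess), CH2Cl2, 23 °C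
Reagents that add atoms: none
Why: allylic alcohol oxidation with MnO2 should stop after one of the two equivalent CH2OH groups because the enal formed deactivates the second one; the C2=C3 geometry is erased in step 5, so both isomers serve.

Step 5
Reactants: 6 (6E)-2-(hydroxymethyl)-3-methylocta-2,6-dien-4-ynal
Product: 7 (1Z,6E)-1-(tert-butyldimethylsilyloxy)-2-[(tert-butyldimethylsilyloxy)methyl]-3-methylideneocta-1,6-dien-4-yne
Conditions: TBSOTf (2.5 equiv), Et3N, CH2Cl2, −78 to 0 °C
Reagents that add atoms: tert-butyldimethylsilyl triflate CC(C)(C)[Si](C)(C)OS(=O)(=O)C(F)(F)F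
Why: soft enolisation of the enal (silyl triflate and amine, γ-deprotonation of the only γ-CH3) should give the 1-silyloxydiene while the primary alcohol is silylated in the same flask (silyl dienol ether formation).

Step 6
Reactants: 7 (1Z,6E)-1-(tert-butyldimethylsilyloxy)-2-[(tert-butyldimethylsilyloxy)methyl]-3-methylideneocta-1,6-dien-4-yne; 8 methylglyoxal (2-oxopropanal)
Product: 10 (5S,6R)-5-(tert-butyldimethylsilyloxy)-2-[(tert-butyldimethylsilyloxy)methyl]-6-hydroxy-6-methyl-3-[(3E)-pent-3-en-1-yn-1-yl]cyclohex-2-en-1-one, via silyl aldol 9 (not isolated)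
Conditions: first stage: 8 (1.2 equiv), chiral 3,3′-bis[3,5-bis(trifluoromethyl)phenyl]-1,1′-binaphthyl-2,2′-disulfonimide (5 mol %), toluene, −78 °C, with aminoindanol-derived N-pentafluorophenyl triazolium tetrafluoroborate (15 mol %) already present; second stage, same flask: Et3N (15 mol %), −20 to 23 °C
Reagents that add atoms: none
Why: In the first stage the silylated disulfonimide activates the aldehyde carbonyl of 8, the diene 7 attacks through its terminal CH2 (C5, the γ-position) and the silyl group ends on the new secondary oxygen, which forms C5–C6 and gives back the enal as 9 (vinylogous Mukaiyama aldol with silyl transfer). In the second stage the carbene from the triazolium salt adds to the enal carbonyl, the enaminol so formed (an acyl-anion equivalent at C8) adds to the neighbouring methyl ketone in a 6-exo-trig closure and the catalyst is released, which forms C7–C8 and the tertiary alcohol (intramolecular crossed aldehyde–ketone benzoin reaction). The closest known reaction types are the catalytic enantioselective vinylogous Mukaiyama aldol of aldehyde-derived silyl dienol ethers and the carbene-catalysed cyclisation of keto-aldehydes to α-hydroxy tetralones. C6 (6S) should be set by the chiral counter-anion in the aldol stage and C7 (7R) by the chiral triazolium catalyst, with the bulky 6-silyloxy group pseudo-equatorial in the half-chair; the two catalyst enantiomers are chosen as the pair that gives the 6,7-trans arrangement of the oxygens. The step needs γ- over α-attack of the diene (C8a is fully substituted), attack on the aldehyde and not the ketone of 8 (the aldehyde is the more electrophilic carbonyl), acyl-anion and not homoenolate reactivity of the enal (the β-carbon C4a is fully substituted) and no epimerisation at C6 of 9 (weak amine base, fast closure). Closure also needs the formyl group cis to the C5 chain, and any other isomer should equilibrate through the dienolate under the basic second stage.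

Step 7
Reactants: 11 2,4-dihydroxy-6-methylbenzaldehyde
Product: 12 2-hydroxy-6-methyl-4-(triisopropylsilyloxy)benzaldehyde
Conditions: TIPSCl (1.05 equiv), imidazole, CH2Cl2, 0 °C
Reagents that add atoms: chlorotriisopropylsilane CC(C)[Si](Cl)(C(C)C)C(C)C
Why: phenol silylation should take the free 4-OH, since the 2-OH is held in a hydrogen bond to the aldehyde and flanked by it.

Step 8
Reactants: 12 2-hydroxy-6-methyl-4-(triisopropylsilyloxy)benzaldehyde
Product: 13 2-methoxy-6-methyl-4-(triisopropylsilyloxy)benzaldehyde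
Conditions: MeI, Ag2O, MeCN, 23 °C, dark
Reagents that add atoms: iodomethane CI
Why: O-methylation of the remaining phenol with Ag2O and MeI (Williamson-type ether synthesis) proceeds without soluble base and so should spare the aryl silyl ether.

Step 9
Reactants: 13 2-methoxy-6-methyl-4-(triisopropylsilyloxy)benzaldehyde
Product: 14 2-methoxy-6-methyl-4-(triisopropylsilyloxy)benzoic acid
Conditions: NaClO2, NaH2PO4, 2-methylbut-2-ene, t-BuOH/H2O, 23 °C
Reagents that add atoms: sodium chlorite [Na+].[O-]Cl=O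
Why: Pinnick oxidation converts even a doubly ortho-substituted aldehyde to the acid, and the alkene scavenger keeps hypochlorite away from the electron-rich ring.

Step 10
Reactants: 10 (5S,6R)-5-(tert-butyldimethylsilyloxy)-2-[(tert-butyldimethylsilyloxy)methyl]-6-hydroxy-6-methyl-3-[(3E)-pent-3-en-1-yn-1-yl]cyclohex-2-en-1-one; 14 2-methoxy-6-methyl-4-(triisopropylsilyloxy)benzoic acid
Product: 16 (1R,6S)-6-(tert-butyldimethylsilyloxy)-3-[(tert-butyldimethylsilyloxy)methyl]-1-methyl-2-oxo-4-[(3E)-pent-3-en-1-yn-1-yl]cyclohex-3-en-1-yl 2-methoxy-6-methyl-4-(triisopropylsilyloxy)benzoate, via acid chloride 15 (not isolated)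
Conditions: 14, (COCl)2, DMF (cat.), CH2Cl2, 0 to 23 °C, evaporate; then 10, DMAP, Et3N, CH2Cl2, 23 to 40 °C
Reagents that add atoms: none
Why: acylation of the only free hydroxyl, the tertiary α-ketol OH, by the aroyl chloride under nucleophilic catalysis (esterification through the acylpyridinium) leaves the C7–O bond intact, so the configuration is kept.

Step 11
Reactants: 16 (1R,6S)-6-(tert-butyldimethylsilyloxy)-3-[(tert-butyldimethylsilyloxy)methyl]-1-methyl-2-oxo-4-[(3E)-pent-3-en-1-yn-1-yl]cyclohex-3-en-1-yl 2-methoxy-6-methyl-4-(triisopropylsilyloxy)benzoate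
Product: 17 (1R,6S)-6-(tert-butyldimethylsilyloxy)-3-(hydroxymethyl)-1-methyl-2-oxo-4-[(3E)-pent-3-en-1-yn-1-yl]cyclohex-3-en-1-yl 2-methoxy-6-methyl-4-(triisopropylsilyloxy)benzoate
Conditions: HF·pyridine, pyridine, THF, 0 °C
Reagents that add atoms: none
Why: buffered fluoride desilylation should cleave the unhindered primary allylic silyl ether well before the secondary one next to the quaternary carbon (chemoselective silyl ether cleavage).

Step 12
Reactants: 17 (1R,6S)-6-(tert-butyldimethylsilyloxy)-3-(hydroxymethyl)-1-methyl-2-oxo-4-[(3E)-pent-3-en-1-yn-1-yl]cyclohex-3-en-1-yl 2-methoxy-6-methyl-4-(triisopropylsilyloxy)benzoate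
Product: 18 (6S,7R)-6-(tert-butyldimethylsilyloxy)-7-methyl-8-oxo-3-[(1E)-prop-1-en-1-yl]-5,6,7,8-tetrahydro-1H-isochromen-7-yl 2-methoxy-6-methyl-4-(triisopropylsilyloxy)benzoate
Conditions: Ph3PAuNTf2 (5 mol %), CH2Cl2, 0 to 23 °C
Reagents that add atoms: none
Why: gold-catalysed 6-endo-dig hydroalkoxylation of the cis-enynol should place the oxygen on the distal alkyne carbon (C3), which is δ to the C8 ketone and carries the propenyl group, and the C6 oxygen stays silylated so that only the C1 hydroxyl can add.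

Step 13
Reactants: 18 (6S,7R)-6-(tert-butyldimethylsilyloxy)-7-methyl-8-oxo-3-[(1E)-prop-1-en-1-yl]-5,6,7,8-tetrahydro-1H-isochromen-7-yl 2-methoxy-6-methyl-4-(triisopropylsilyloxy)benzoate
Product: 19 (6S,7R)-6-hydroxy-7-methyl-8-oxo-3-[(1E)-prop-1-en-1-yl]-5,6,7,8-tetrahydro-1H-isochromen-7-yl 4-hydroxy-2-methoxy-6-methylbenzoate
Conditions: HF·pyridine (excess), THF, 0 to 23 °C
Reagents that add atoms: none
Why: global fluoride desilylation under mildly acidic conditions should free the secondary alcohol and the phenol while avoiding the base that would invite retro-aldol cleavage or acyl shift from O7 to O6.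

**Compound list**

1 | diethyl 2-acetylpropanedioate | CCOC(=O)C(C(C)=O)C(=O)OCC | starting material
2 | diethyl 2-[1-(trifluoromethylsulfonyloxy)ethylidene]propanedioate | CCOC(=O)C(=C(C)OS(=O)(=O)C(F)(F)F)C(=O)OCC | intermediate
3 | (3E)-pent-3-en-1-yne | C/C=C/C#C | starting material
4 | diethyl 2-[(5E)-hept-5-en-3-yn-2-ylidene]propanedioate | CCOC(=O)C(=C(C)C#C/C=C/C)C(=O)OCC | intermediate
5 | 2-[(5E)-hept-5-en-3-yn-2-ylidene]propane-1,3-diol | C/C=C/C#CC(C)=C(CO)CO | intermediate
6 | (6E)-2-(hydroxymethyl)-3-methylocta-2,6-dien-4-ynal, both C2=C3 isomers, 2E isomer drawn | O=C/C(CO)=C(\C)C#C/C=C/C | intermediate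
7 | (1Z,6E)-1-(tert-butyldimethylsilyloxy)-2-[(tert-butyldimethylsilyloxy)methyl]-3-methylideneocta-1,6-dien-4-yne | C=C(C#C/C=C/C)/C(CO[Si](C)(C)C(C)(C)C)=C/O[Si](C)(C)C(C)(C)C | intermediate
8 | methylglyoxal (2-oxopropanal) | CC(=O)C=O | starting material
9 | (2E,5S)-5-(tert-butyldimethylsilyloxy)-2-[(tert-butyldimethylsilyloxy)methyl]-6-oxo-3-[(3E)-pent-3-en-1-yn-1-yl]hept-2-enal | O=C/C(CO[Si](C)(C)C(C)(C)C)=C(C#C/C=C/C)\C[C@H](O[Si](C)(C)C(C)(C)C)C(C)=O | intermediate
10 | (5S,6R)-5-(tert-butyldimethylsilyloxy)-2-[(tert-butyldimethylsilyloxy)methyl]-6-hydroxy-6-methyl-3-[(3E)-pent-3-en-1-yn-1-yl]cyclohex-2-en-1-one | C/C=C/C#CC1=C(CO[Si](C)(C)C(C)(C)C)C(=O)[C@](C)(O)[C@@H](O[Si](C)(C)C(C)(C)C)C1 | intermediate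
11 | 2,4-dihydroxy-6-methylbenzaldehyde | Cc1cc(O)cc(O)c1C=O | starting material
12 | 2-hydroxy-6-methyl-4-(triisopropylsilyloxy)benzaldehyde | Cc1cc(O[Si](C(C)C)(C(C)C)C(C)C)cc(O)c1C=O | intermediate
13 | 2-methoxy-6-methyl-4-(triisopropylsilyloxy)benzaldehyde | COc1cc(O[Si](C(C)C)(C(C)C)C(C)C)cc(C)c1C=O | intermediate
14 | 2-methoxy-6-methyl-4-(triisopropylsilyloxy)benzoic acid | COc1cc(O[Si](C(C)C)(C(C)C)C(C)C)cc(C)c1C(=O)O | intermediate
15 | 2-methoxy-6-methyl-4-(triisopropylsilyloxy)benzoyl chloride | COc1cc(O[Si](C(C)C)(C(C)C)C(C)C)cc(C)c1C(=O)Cl | intermediate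
16 | (1R,6S)-6-(tert-butyldimethylsilyloxy)-3-[(tert-butyldimethylsilyloxy)methyl]-1-methyl-2-oxo-4-[(3E)-pent-3-en-1-yn-1-yl]cyclohex-3-en-1-yl 2-methoxy-6-methyl-4-(triisopropylsilyloxy)benzoate | C/C=C/C#CC1=C(CO[Si](C)(C)C(C)(C)C)C(=O)[C@](C)(OC(=O)c2c(C)cc(O[Si](C(C)C)(C(C)C)C(C)C)cc2OC)[C@@H](O[Si](C)(C)C(C)(C)C)C1 | intermediate
17 | (1R,6S)-6-(tert-butyldimethylsilyloxy)-3-(hydroxymethyl)-1-methyl-2-oxo-4-[(3E)-pent-3-en-1-yn-1-yl]cyclohex-3-en-1-yl 2-methoxy-6-methyl-4-(triisopropylsilyloxy)benzoate | C/C=C/C#CC1=C(CO)C(=O)[C@](C)(OC(=O)c2c(C)cc(O[Si](C(C)C)(C(C)C)C(C)C)cc2OC)[C@@H](O[Si](C)(C)C(C)(C)C)C1 | intermediate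
18 | (6S,7R)-6-(tert-butyldimethylsilyloxy)-7-methyl-8-oxo-3-[(1E)-prop-1-en-1-yl]-5,6,7,8-tetrahydro-1H-isochromen-7-yl 2-methoxy-6-methyl-4-(triisopropylsilyloxy)benzoate | C/C=C/C1=CC2=C(CO1)C(=O)[C@](C)(OC(=O)c1c(C)cc(O[Si](C(C)C)(C(C)C)C(C)C)cc1OC)[C@@H](O[Si](C)(C)C(C)(C)C)C2 | intermediate
19 | (6S,7R)-6-hydroxy-7-methyl-8-oxo-3-[(1E)-prop-1-en-1-yl]-5,6,7,8-tetrahydro-1H-isochromen-7-yl 4-hydroxy-2-methoxy-6-methylbenzoate | C/C=C/C1=CC2=C(CO1)C(=O)[C@](C)(OC(=O)c1c(C)cc(O)cc1OC)[C@@H](O)C2 | target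

**Count and risks**

Total steps: 13. Longest linear sequence: 10 (steps 1 to 6, then 10 to 13).

Steps most likely to fail:

1. Step 6. The carbene may be drawn by the conjugated aldehyde into homoenolate or redox pathways, or the acyl-anion equivalent may add to the wrong face of the ketone. The fallback sets out from 9, isolated by stopping step 6 before the amine base is added. Ketyl–carbonyl (pinacol) cyclisation of 9 with SmI2 in THF/t-BuOH at −78 °C should give the cis-1,2-diol F1, with the new tertiary hydroxyl trans to the neighbouring silyloxy group. Oxidation of the allylic secondary alcohol of F1 with MnO2 then comes back to the route at 10.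

2. Step 10. Acyl transfer from the doubly ortho-substituted aroyl chloride to the hindered tertiary alcohol may be too slow, and forcing may start α-ketol rearrangement of 10. The fallback sets out from 10 and builds the arene on the oxygen. Heating 10 with 6-(2,4-dioxopentyl)-2,2-dimethyl-4H-1,3-dioxin-4-one in toluene (acylketene trapping) should give the trioxooctanoate ester F2. Aldol aromatisation with Cs2CO3 and then dilute acid gives the orsellinate ester F3, and silylation of its unchelated 4-OH with TIPSCl and imidazole gives the silyl ether F4. Methylation of the 2-OH with MeI and Ag2O comes back to the route at 16.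

3. Step 12. The hydroxyl may attack the proximal alkyne carbon in a 5-exo mode and drift to a fused furan in place of the 6-endo closure. The fallback sets out from 16. Hydration of the alkyne at the distal carbon with Ph3PAuNTf2 and water in dioxane should give the enone F5. Removal of the primary silyl group with HF·pyridine gives the hydroxy ketone F6, and cyclodehydration with PPTS in toluene (hemiketal formation and loss of water) comes back to the route at 18.

Further compounds

F1 | step 6 | 5-(tert-butyldimethylsilyloxy)-2-[(tert-butyldimethylsilyloxy)methyl]-6-methyl-3-[(3E)-pent-3-en-1-yn-1-yl]cyclohex-2-ene-1,6-diol, 1-OH cis to 6-OH, 6-OH trans to 5-silyloxy | C/C=C/C#CC1=C(CO[Si](C)(C)C(C)(C)C)[C@H](O)[C@](C)(O)[C@@H](O[Si](C)(C)C(C)(C)C)C1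
F2 | step 10 | (1R,6S)-6-(tert-butyldimethylsilyloxy)-3-[(tert-butyldimethylsilyloxy)methyl]-1-methyl-2-oxo-4-[(3E)-pent-3-en-1-yn-1-yl]cyclohex-3-en-1-yl 3,5,7-trioxooctanoate | C/C=C/C#CC1=C(CO[Si](C)(C)C(C)(C)C)C(=O)[C@](C)(OC(=O)CC(=O)CC(=O)CC(C)=O)[C@@H](O[Si](C)(C)C(C)(C)C)C1
F3 | step 10 | (1R,6S)-6-(tert-butyldimethylsilyloxy)-3-[(tert-butyldimethylsilyloxy)methyl]-1-methyl-2-oxo-4-[(3E)-pent-3-en-1-yn-1-yl]cyclohex-3-en-1-yl 2,4-dihydroxy-6-methylbenzoate | C/C=C/C#CC1=C(CO[Si](C)(C)C(C)(C)C)C(=O)[C@](C)(OC(=O)c2c(C)cc(O)cc2O)[C@@H](O[Si](C)(C)C(C)(C)C)C1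
F4 | step 10 | (1R,6S)-6-(tert-butyldimethylsilyloxy)-3-[(tert-butyldimethylsilyloxy)methyl]-1-methyl-2-oxo-4-[(3E)-pent-3-en-1-yn-1-yl]cyclohex-3-en-1-yl 2-hydroxy-6-methyl-4-(triisopropylsilyloxy)benzoate | C/C=C/C#CC1=C(CO[Si](C)(C)C(C)(C)C)C(=O)[C@](C)(OC(=O)c2c(C)cc(O[Si](C(C)C)(C(C)C)C(C)C)cc2O)[C@@H](O[Si](C)(C)C(C)(C)C)C1
F5 | step 12 | (1R,6S)-6-(tert-butyldimethylsilyloxy)-3-[(tert-butyldimethylsilyloxy)methyl]-1-methyl-2-oxo-4-[(3E)-2-oxopent-3-en-1-yl]cyclohex-3-en-1-yl 2-methoxy-6-methyl-4-(triisopropylsilyloxy)benzoate | C/C=C/C(=O)CC1=C(CO[Si](C)(C)C(C)(C)C)C(=O)[C@](C)(OC(=O)c2c(C)cc(O[Si](C(C)C)(C(C)C)C(C)C)cc2OC)[C@@H](O[Si](C)(C)C(C)(C)C)C1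
F6 | step 12 | (1R,6S)-6-(tert-butyldimethylsilyloxy)-3-(hydroxymethyl)-1-methyl-2-oxo-4-[(3E)-2-oxopent-3-en-1-yl]cyclohex-3-en-1-yl 2-methoxy-6-methyl-4-(triisopropylsilyloxy)benzoate | C/C=C/C(=O)CC1=C(CO)C(=O)[C@](C)(OC(=O)c2c(C)cc(O[Si](C(C)C)(C(C)C)C(C)C)cc2OC)[C@@H](O[Si](C)(C)C(C)(C)C)C1
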